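Ring C (C8, C9, C11–C14) is disconnected at C12, its methylene flanked by unbranched C11 and by C13, the carbon that must carry the exocyclic C19. Excising C12 leaves a trans-fused cyclopentanone (C8–C9–C11–C13(=O)–C14), which an Ireland–Claisen rearrangement (quaternary C8, C14) and a rhodium-catalysed 4-pentenal hydroacylation (C11–C13, H-9) assemble from sclareolide-derived drim-8-en-11-ol. The key step, a Lewis-acid-promoted diazoalkane homologation, inserts C12 selectively on the C11 side, expanding the five-membered ring to ring C and keeping the C13 carbonyl for one-carbon homologation. Asymmetric Nozaki–Hiyama–Kishi coupling with 4-bromofuranone and an intramolecular vinylogous aldol condensation then close ring D and the dienyl lactone.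

Key step: step 9

Remark: scalarane-type numbering is used (rings A/B = C1–C10; ring C = C8, C9, C11, C12, C13, C14; ring D = C13–C19, where C19 is the ring-D CH= between C13 and C18; C20 = lactone CH=, C21 = lactone C=O; α is the face of H-5, H-9 and H-14). Compounds 1, 7 and 20 are assumed to be purchased.

Step 1
Reactants: 1 (+)-sclareolide
Product: 2 11-hydroxysclareolide (C11 epimers)
Conditions: KHMDS, THF, −78 °C; 3-phenyl-2-(phenylsulfonyl)oxaziridine, −78 °C; aq. NH4Cl
Reagents that add atoms: 3-phenyl-2-(phenylsulfonyl)oxaziridine, O=S(=O)(c1ccccc1)N1OC1c1ccccc1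
Why: Enolate α-hydroxylation of the γ-lactone with an N-sulfonyloxaziridine should place oxygen on C11; the configuration of the new carbinol is immaterial because C11 becomes sp2 in step 3.

Step 2
Reactants: 2 11-hydroxysclareolide
Product: 3 13,14,15,16-tetranorlabdane-8α,11,12-triol (C11 epimers)
Conditions: LiAlH4, THF, 0 °C → reflux
Reagents that add atoms: none
Why: Hydride reduction of the lactone should open it to the tertiary 8α-alcohol and the vicinal 11,12-diol without touching C5, C8, C9 or C10.

Step 3
Reactants: 3 13,14,15,16-tetranorlabdane-8α,11,12-triol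
Product: 5 drim-8-en-11-al, via 8α-hydroxydriman-11-al 4 (not isolated)
Conditions: NaIO4, THF/H2O, 0 °C → rt; then p-TsOH·H2O (cat.), PhMe, 80 °C
Reagents that add atoms: none
Why: Periodate (Malaprade) cleavage of the 11,12-glycol excises C12, and acid-catalysed dehydration of the resulting β-hydroxy aldehyde should funnel to the conjugated tetrasubstituted Δ8(9)-enal.

Step 4
Reactants: 5 drim-8-en-11-al
Product: 6 drim-8-en-11-ol
Conditions: NaBH4, CeCl3·7H2O, MeOH, 0 °C
Reagents that add atoms: none
Why: Luche reduction should give clean 1,2-reduction of the tetrasubstituted enal to the primary allylic alcohol needed for the [3,3] shift.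

Step 5
Reactants: 6 drim-8-en-11-ol; 7 4-(benzyloxy)butanoic acid
Product: 8 drim-8-en-11-yl 4-(benzyloxy)butanoate
Conditions: EDC·HCl, DMAP, CH2Cl2, rt
Reagents that add atoms: none
Why: Carbodiimide/DMAP (Steglich) esterification joins the hindered primary allylic alcohol to the acid that carries C13–C16.

Step 6
Reactants: 8 drim-8-en-11-yl 4-(benzyloxy)butanoate
Product: 12 methyl 4-(benzyloxy)-2-(2,5,5,8a-tetramethyl-1-methylenedecahydronaphthalen-2-yl)butanoate (8β-CH3; C14 on the α-face of C8; exocyclic C9=C11H2), via silyl ketene acetal 9 (not isolated), via silyl ester 10 (not isolated), via carboxylic acid 11 (not isolated)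
Conditions: LDA, THF/DMPU (4:1), −78 °C; TBSCl, −78 °C → rt; PhMe, 90 °C; 1 M HCl/THF; then TMSCHN2, PhMe/MeOH, rt
Reagents that add atoms: (trimethylsilyl)diazomethane, C[Si](C)(C)C=[N+]=[N-]
Why: Ireland–Claisen rearrangement: the (Z)-silyl ketene acetal (enolisation in THF/DMPU) should rearrange through a chair transition state on the α-face of the Δ8 alkene (anti to the axial C10 methyl), creating the quaternary C8 (8β-CH3) and C14 with H-14 anti to that methyl as in the target, and methylation of the acid with TMSCHN2 gives the ester.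

Step 7
Reactants: 12 methyl ester
Product: 13 4-(benzyloxy)-2-(2,5,5,8a-tetramethyl-1-methylenedecahydronaphthalen-2-yl)butanal (C13 aldehyde)
Conditions: DIBAL-H (1.1 equiv), CH2Cl2, −78 °C; aq. potassium sodium tartrate
Reagents that add atoms: none
Why: DIBAL-H partial reduction: the tetrahedral aluminium hemiacetal of the hindered α-branched ester should persist at −78 °C and release the aldehyde only on work-up, leaving C14 untouched.

Step 8
Reactants: 13 C13 aldehyde
Product: 14 3-[2-(benzyloxy)ethyl]-3a,6,6,9a-tetramethyldodecahydro-1H-cyclopenta[a]naphthalen-2-one (trans-fused cyclopentanone C8–C9–C11–C13(=O)–C14; 8β-CH3, 9α-H, 14α-H)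
Conditions: [Rh(dppe)(acetone)2]BF4 (5 mol %), CH2Cl2, rt
Reagents that add atoms: none
Why: Rh(I)-catalysed intramolecular hydroacylation of a 4-pentenal: acyl–Rh–H from the aldehyde adds syn across the exocyclic C9=C11 bond from the α-face (the tether leaves C8 on that face and the axial C8 and C10 methyl groups block the β-face), so H-9 is α, and reductive elimination forms C11–C13 to give the trans-fused cyclopentanone.

Step 9
Reactants: 14 trans-fused cyclopentanone
Product: 16 1-[2-(benzyloxy)ethyl]-4b,8,8,10a-tetramethyltetradecahydrophenanthren-2(1H)-one (ring-C 13-ketone; 8β-CH3, 9α-H, 14α-H), via α-silyl ketone 15 (not isolated)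
Conditions: TMSCHN2 (1.3 equiv), BF3·OEt2 (1.2 equiv), CH2Cl2, −78 → −30 °C; then 1 M HCl, THF, rt
Reagents that add atoms: (trimethylsilyl)diazomethane, C[Si](C)(C)C=[N+]=[N-]
Why: The BF3-activated C13 carbonyl of 14 is attacked by the nucleophilic carbon of TMSCHN2 to give a β-oxido diazonium betaine, and loss of N2 with a concerted 1,2-shift of a ring bond inserts the new carbon (C12) into the five-membered ring; the α-silyl ketone 15 is protodesilylated on acidic work-up. The closest known reaction type is the Lewis-acid-promoted diazoalkane homologation of cycloalkanones (Büchner–Curtius–Schlotterbeck/Tiffeneau–Demjanov type). Ring C reaches its final size by ring expansion (1,2-alkyl shift) and not by cyclisation, so no ring-closure geometry has to be met and the trans B/C fusion is inherited from 14. No permanent stereocentre is created: C8, C9 and C14 are untouched (C14 stays α to the carbonyl but is not enolised at low temperature) and the silyl-bearing C12 centre is erased on desilylation. The step needs migration of C11 rather than C14 and a single homologation. The first should follow because the unbranched C11H2 migrates in preference to the branched C14H next to quaternary C8; the second because the strained trans-hydrindanone is more reactive than the α-branched cyclohexanone product and the reagent is used in slight excess only.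

Step 10
Reactants: 16 ring-C 13-ketone
Product: 17 13-(methoxymethylene) enol ether of 16 (E/Z mixture)
Conditions: Ph3P(CH2OMe)Cl, KHMDS, THF, 0 °C → rt
Reagents that add atoms: (methoxymethyl)triphenylphosphonium chloride, COC[P+](c1ccccc1)(c1ccccc1)c1ccccc1.[Cl-]
Why: Wittig methoxymethylenation turns the C13 ketone into a methyl enol ether, the masked C19 aldehyde that tolerates the next four steps; the alkene geometry is irrelevant.

Step 11
Reactants: 17 enol ether
Product: 18 primary C16 alcohol (2-[2-(methoxymethylene)-4b,8,8,10a-tetramethyltetradecahydrophenanthren-1-yl]ethanol)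
Conditions: Li, NH3(l), THF, −78 °C; NH4Cl
Reagents that add atoms: none
Why: Dissolving-metal cleavage of the benzyl ether (Birch-type conditions) frees the C16 alcohol while the isolated enol ether and the stereocentres are inert.

Step 12
Reactants: 18 primary C16 alcohol
Product: 19 C16 aldehyde ([2-(methoxymethylene)-4b,8,8,10a-tetramethyltetradecahydrophenanthren-1-yl]acetaldehyde)
Conditions: TPAP (5 mol %), NMO, 4 Å MS, CH2Cl2, rt
Reagents that add atoms: none
Why: Ley–Griffith oxidation is non-acidic, so the primary alcohol should become the C16 aldehyde without hydrolysing the enol ether.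

Step 13
Reactants: 19 C16 aldehyde; 20 4-bromofuran-2(5H)-one
Product: 21 (16R)-carbinol, 4-[(1R)-1-hydroxy-2-(ring-C-yl)ethyl]furan-2(5H)-one (16α-OH)
Conditions: CrCl2 (3 equiv), NiCl2 (cat.), chiral N-[2-(4-isopropyl-4,5-dihydrooxazol-2-yl)-6-methylphenyl]methanesulfonamide (enantiomer matched to 16R), Et3N, THF, rt
Reagents that add atoms: none
Why: Nozaki–Hiyama–Kishi coupling: Ni(0) inserts into the β-bromo-butenolide C–Br bond, transmetalation gives a C17–Cr(III) species that adds chemoselectively to the aldehyde, and the chiral sulfonamide–oxazoline ligand on chromium (asymmetric NHK), not the remote C14 centre, should control the new 16R carbinol.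

Step 14
Reactants: 21 (16R)-carbinol
Product: 22 16α-acetate of 21
Conditions: Ac2O, pyridine, DMAP (cat.), CH2Cl2, 0 °C
Reagents that add atoms: acetic anhydride, CC(=O)OC(C)=O
Why: DMAP-catalysed acylation installs the acetate of the target and, done directly on the crude alcohol, blocks translactonisation of the hydroxyalkyl butenolide.

Step 15
Reactants: 22 16α-acetate
Product: 23 C19 aldehyde (13-formyl, 13β-H, equatorial; 16α-OAc; butenolide intact)
Conditions: 2 M HCl, THF, 0 °C → rt
Reagents that add atoms: water, O
Why: Acid-catalysed enol-ether hydrolysis unmasks the C19 aldehyde, and C-protonation at C13 under equilibrating conditions should leave the equatorial formyl group (13β-H) trans to the equatorial C14 chain.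

Step 16
Reactants: 23 C19 aldehyde
Product: 26 target CNP0193439.1, via aldol adduct 24 (not isolated), via mesylate 25 (not isolated)
Conditions: DBU, CH2Cl2, −20 °C → rt; then MsCl, Et3N, 0 °C → rt
Reagents that add atoms: none
Why: Intramolecular direct vinylogous aldol addition (γ-deprotonation of the butenolide at C18 by DBU, 7-(enolendo)-exo-trig attack on the C19 aldehyde) closes ring D, and mesylation followed by E1cB loss of mesylate gives the γ-ylidene butenolide whose C19=C18 geometry is dictated by the seven-membered ring, while the epimerisable C13 settles in the trans-fused arrangement.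

Compound list

1 | (+)-sclareolide | O=C1C[C@H]2[C@@](C)(CC[C@H]3C(C)(C)CCC[C@]23C)O1 | starting material
2 | 11-hydroxysclareolide (C11 epimers) | O=C1C(O)[C@H]2[C@@](C)(CC[C@H]3C(C)(C)CCC[C@]23C)O1 | intermediate
3 | 13,14,15,16-tetranorlabdane-8α,11,12-triol (C11 epimers) | OCC(O)[C@H]1[C@](C)(O)CC[C@H]2C(C)(C)CCC[C@]12C | intermediate
4 | 8α-hydroxydriman-11-al | O=C[C@H]1[C@](C)(O)CC[C@H]2C(C)(C)CCC[C@]12C | intermediate
5 | drim-8-en-11-al | O=CC1=C(C)CC[C@H]2C(C)(C)CCC[C@]12C | intermediate
6 | drim-8-en-11-ol | OCC1=C(C)CC[C@H]2C(C)(C)CCC[C@]12C | intermediate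
7 | 4-(benzyloxy)butanoic acid | OC(=O)CCCOCc1ccccc1 | starting material
8 | drim-8-en-11-yl 4-(benzyloxy)butanoate | O=C(CCCOCc1ccccc1)OCC1=C(C)CC[C@H]2C(C)(C)CCC[C@]12C | intermediate
9 | (Z)-O-(tert-butyldimethylsilyl) ketene acetal of 8 | CC(C)(C)[Si](C)(C)O/C(=C\CCOCc1ccccc1)OCC1=C(C)CC[C@H]2C(C)(C)CCC[C@]12C | intermediate
10 | tert-butyldimethylsilyl ester of acid 11 | CC(C)(C)[Si](C)(C)OC(=O)[C@@H](CCOCc1ccccc1)[C@]1(C)CC[C@H]2C(C)(C)CCC[C@]2(C)C1=C | intermediate
11 | 4-(benzyloxy)-2-(2,5,5,8a-tetramethyl-1-methylenedecahydronaphthalen-2-yl)butanoic acid (8β-CH3, C14 on the α-face of C8, H-14 as in target) | OC(=O)[C@@H](CCOCc1ccccc1)[C@]1(C)CC[C@H]2C(C)(C)CCC[C@]2(C)C1=C | intermediate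
12 | methyl ester of 11 | COC(=O)[C@@H](CCOCc1ccccc1)[C@]1(C)CC[C@H]2C(C)(C)CCC[C@]2(C)C1=C | intermediate
13 | 4-(benzyloxy)-2-(2,5,5,8a-tetramethyl-1-methylenedecahydronaphthalen-2-yl)butanal | O=C[C@@H](CCOCc1ccccc1)[C@]1(C)CC[C@H]2C(C)(C)CCC[C@]2(C)C1=C | intermediate
14 | 3-[2-(benzyloxy)ethyl]-3a,6,6,9a-tetramethyldodecahydro-1H-cyclopenta[a]naphthalen-2-one (trans-fused; 8β-CH3, 9α-H, 14α-H) | O=C1C[C@H]2[C@@](C)(CC[C@H]3C(C)(C)CCC[C@]23C)[C@@H]1CCOCc1ccccc1 | intermediate
15 | 12-(trimethylsilyl) derivative of ketone 16 (C12 epimers) | O=C1C([Si](C)(C)C)C[C@H]2[C@@](C)(CC[C@H]3C(C)(C)CCC[C@]23C)[C@@H]1CCOCc1ccccc1 | intermediate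
16 | 1-[2-(benzyloxy)ethyl]-4b,8,8,10a-tetramethyltetradecahydrophenanthren-2(1H)-one (ring-C 13-ketone; 8β-CH3, 9α-H, 14α-H) | O=C1CC[C@H]2[C@@](C)(CC[C@H]3C(C)(C)CCC[C@]23C)[C@@H]1CCOCc1ccccc1 | intermediate
17 | 13-(methoxymethylene) enol ether of 16 (E/Z) | COC=C1CC[C@H]2[C@@](C)(CC[C@H]3C(C)(C)CCC[C@]23C)[C@@H]1CCOCc1ccccc1 | intermediate
18 | 2-[2-(methoxymethylene)-4b,8,8,10a-tetramethyltetradecahydrophenanthren-1-yl]ethanol (C16 alcohol) | COC=C1CC[C@H]2[C@@](C)(CC[C@H]3C(C)(C)CCC[C@]23C)[C@@H]1CCO | intermediate
19 | [2-(methoxymethylene)-4b,8,8,10a-tetramethyltetradecahydrophenanthren-1-yl]acetaldehyde (C16 aldehyde) | COC=C1CC[C@H]2[C@@](C)(CC[C@H]3C(C)(C)CCC[C@]23C)[C@@H]1CC=O | intermediate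
20 | 4-bromofuran-2(5H)-one | O=C1OCC(Br)=C1 | starting material
21 | 4-[(1R)-1-hydroxy-2-(2-(methoxymethylene)-4b,8,8,10a-tetramethyltetradecahydrophenanthren-1-yl)ethyl]furan-2(5H)-one (16R, 16α-OH) | COC=C1CC[C@H]2[C@@](C)(CC[C@H]3C(C)(C)CCC[C@]23C)[C@@H]1C[C@@H](O)C1=CC(=O)OC1 | intermediate
22 | 16α-acetate of 21 | COC=C1CC[C@H]2[C@@](C)(CC[C@H]3C(C)(C)CCC[C@]23C)[C@@H]1C[C@@H](OC(C)=O)C1=CC(=O)OC1 | intermediate
23 | C19 aldehyde (13-formyl, 13β-H; 16α-OAc; 4-substituted furan-2(5H)-one) | O=C[C@H]1CC[C@H]2[C@@](C)(CC[C@H]3C(C)(C)CCC[C@]23C)[C@@H]1C[C@@H](OC(C)=O)C1=CC(=O)OC1 | intermediate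
24 | aldol adduct (ring D closed, 19-OH, 18-H; C18/C19 epimers) | CC(=O)O[C@@H]1C[C@@H]2[C@@H](C(O)C3OC(=O)C=C31)CC[C@H]1[C@@]2(C)CC[C@H]2C(C)(C)CCC[C@]12C | intermediate
25 | 19-mesylate of 24 | CC(=O)O[C@@H]1C[C@@H]2[C@@H](C(OS(C)(=O)=O)C3OC(=O)C=C31)CC[C@H]1[C@@]2(C)CC[C@H]2C(C)(C)CCC[C@]12C | intermediate
26 | CNP0193439.1 (16α-acetoxy, 13β-H, 14α-H; C19=C18/C17=C20 dienyl γ-lactone) | CC(=O)O[C@@H]1C[C@@H]2[C@@H](C=C3OC(=O)C=C31)CC[C@H]1[C@@]2(C)CC[C@H]2C(C)(C)CCC[C@]12C | target

Total step count: 16. Longest linear sequence: 16 steps (1 → 26).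

Steps most likely to fail

Step 8. The cationic rhodium catalyst may be deactivated by decarbonylation of the aldehyde, hydrometalation of the doubly neopentylic 1,1-disubstituted alkene may be too slow, or facial control at C9 may be lost. The fallback sets out from 12 and comes back at 14. Hydroboration of the exocyclic alkene of 12 from the α-face (BH3·THF) and iodinolysis of the primary alkylborane in the same flask (I2, NaOMe, MeOH) would give the 11-iodo ester F1. Intramolecular nucleophilic acyl substitution promoted by SmI2 (cat. Fe(dbm)3, THF, −30 °C) would then close the same trans-fused cyclopentanone 14. Here C11 is the nucleophile and the ester carbon C13 the electrophile, an anionic 5-exo-trig acylation in place of the metal-hydride addition.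

Step 9. The branched C14 may migrate in competition with C11, giving the regioisomeric cyclohexanone, or the product may be homologated a second time. The fallback sets out from 14 and comes back at 16; it is a Saegusa–Ito-type ring expansion whose regiochemistry is fixed by enolisation. Kinetic deprotonation towards C11 (LDA, TMSCl, THF, −78 °C) would give the trimethylsilyl enol ether F2, and Simmons–Smith cyclopropanation (Et2Zn, CH2I2) the silyloxycyclopropane F3. FeCl3 (DMF, 0 °C) would cleave the internal cyclopropane bond through the β-keto radical to the ring-expanded β-chloro ketone F4, and NaOAc (MeOH, reflux) would eliminate HCl to the Δ11-enone F5. Homogeneous hydrogenation (H2, RhCl(PPh3)3, benzene), which spares the benzyl ether, would then give 16.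

Step 6. Enolisation may not be Z-selective enough, or the rearrangement may leak through a boat transition state, eroding the diastereoselectivity at C14; the [3,3] shift onto the tetrasubstituted alkene may also be slow. The fallback sets out from 6 and comes back at 12. An orthoester (Johnson–Claisen) rearrangement of 6 with trimethyl orthoacetate (cat. propionic acid, 140 °C), which involves no enolate geometry, would give the unbranched methyl ester F6 with the quaternary C8 already in place. Deprotonation (LDA, THF/DMPU, −78 °C) and alkylation with 2-(benzyloxy)ethyl iodide would then install the C14 side chain under steric control by the neighbouring quaternary centre, returning to 12.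

Further compounds

F1 | step 8 | methyl 4-(benzyloxy)-2-[1-(iodomethyl)-2,5,5,8a-tetramethyldecahydronaphthalen-2-yl]butanoate (9α-H, C11 iodide) | COC(=O)[C@@H](CCOCc1ccccc1)[C@]1(C)CC[C@H]2C(C)(C)CCC[C@]2(C)[C@H]1CI
F2 | step 9 | trimethylsilyl enol ether of 14 (C11=C13) | C[Si](C)(C)OC1=C[C@H]2[C@@](C)(CC[C@H]3C(C)(C)CCC[C@]23C)[C@@H]1CCOCc1ccccc1
F3 | step 9 | silyloxycyclopropane from F2 (cyclopropane C11–C12–C13) | C[Si](C)(C)OC12CC1[C@H]1[C@@](C)(CC[C@H]3C(C)(C)CCC[C@]13C)[C@@H]2CCOCc1ccccc1
F4 | step 9 | 11-chloro derivative of ketone 16 (β-chloro ketone) | O=C1CC(Cl)[C@H]2[C@@](C)(CC[C@H]3C(C)(C)CCC[C@]23C)[C@@H]1CCOCc1ccccc1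
F5 | step 9 | Δ11-enone corresponding to 16 | O=C1C=C[C@H]2[C@@](C)(CC[C@H]3C(C)(C)CCC[C@]23C)[C@@H]1CCOCc1ccccc1
F6 | step 6 | methyl (2,5,5,8a-tetramethyl-1-methylenedecahydronaphthalen-2-yl)acetate (8β-CH3) | COC(=O)C[C@]1(C)CC[C@H]2C(C)(C)CCC[C@]2(C)C1=C
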